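I split the substrate first: it goes two ways, into target and into the dormant form.

| setting | grey | blue | flask |
|---|---|---|---|
| substrate | 0.025 M | 0.10 M | 0.050 M |
| remark | run made earlier | run made earlier |  |
| time |  |  | 1.0 h |

| run | time / min | target / % | substrate / % |
|---|---|---|---|
| grey | 0.500 | 12.2 | 47.5 |
| grey | 1.00 | 13.5 | 27.7 |
| grey | 2.00 | 9.7 | 13.7 |
| grey | 5.00 | 0.8 | 8.3 |
| grey | 10.0 | 0 | 5.9 |
| grey | 20.0 | 0.4 | 6.5 |
| grey | 50.0 | 0.7 | 6.3 |
| blue | 0.500 | 36.4 | 30.6 |
| blue | 1.00 | 42.0 | 15.7 |
| blue | 2.00 | 42.6 | 8.1 |
| blue | 5.00 | 39.9 | 4.3 |
| blue | 10.0 | 36.2 | 4.4 |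
| blue | 20.0 | 28.4 | 5.3 |
| blue | 50.0 | 12.1 | 6.8 |

(standard deviation of a reading: 0.5 percentage points)

- a species is counted by the substrate in it: one target or crystals counts as two
- amounts and yields of target count crystals too
- given per volume of solution although it is solid: crystals
- steps under discussion: 2 substrate <-> target; crystals <-> target; substrate <-> dormant form

* when, up to 1.0 h, the flask holds most target, in min
* the amount of target, in percent of the substrate charged, at that time

The balance gives the dormant form at the first reading. Target over dormant form there read 0.303 in grey and 1.10 in blue, a factor 3.63 for a charge factor 4.00. Target takes substrate in pairs, so I let this ratio follow the charge. The flask's charge is twice grey's and half blue's, so I took the middle: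

N = 0.578

This N is my estimate of the flask's selectivity factor, substrate in target per substrate in the dormant form at the time of the first reading. Of the substrate that leaves, target should get the share

N/(1+N) = 0.366

If one number were enough, each run's highest reading over its share would be the same. Grey gave 0.581 and blue 0.812, so it wasn't. Their mean gave me 25.5% for the flask, with the peak between 1.00 min and 2.00 min.

The forecast said 1.3 min (1 min to 1.8 min) and 27% (24% to 30%), above mine. One of its grounds: “That is the signature of crystals holding dissolved target at saturation”.

The flask held most target at 1.30 min: 26.8%.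

    2 substrate ⇌ target (K = 9.27 M⁻¹, k = 0.235 M⁻¹ s⁻¹)
    crystals ⇌ target, rate k2*(cs2 - [target]) while solid is left; crystals form when [target] > cs2 (solubility = 0.540 mM, k = 0.0974 s⁻¹)
    substrate ⇌ dormant form (K = 14.0, k = 0.0198 s⁻¹)

At that time the flask's dormant form stood at 57.1%, and the flask's best was 0.732 of its share 0.366, above grey's 0.581 and below blue's 0.812. For the neighbour charged with 0.12 M, N grows to 1.39, a share of 0.581. With blue's 0.812 that makes 47.2%, and that neighbour's best was 46.5%.

The readings stem from a simulated flask with made-up constants, and the scatter is random.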